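At 61 min the ochre flask holds 40.99 mM of target, 82.0% of its starting material. The violet flask holds the same free catalyst as the ochre flask, but its starting material and partner both stand 4.00 times higher, with partner over starting material at 1.20 in each. What has to be found is whether violet ends where ochre ends.

| flask | starting material | partner | free catalyst | time |
|---|---|---|---|---|
| ochre | 50.0 mM | 60.0 mM | 1.50 mM |  |
| red | 20.0 mM | 30.0 mM | 1.50 mM |  |
| amber | 50.0 mM | 90.0 mM | 1.50 mM |  |
| green | 150 mM | 60.0 mM | 1.50 mM |  |
| violet | 200 mM | 240 mM | 1.50 mM | 61 min |

| ochre run: time / min | ochre run: [target] / mM | red run: time / min | red run: [target] / mM | amber run: time / min | amber run: [target] / mM | green run: time / min | green run: [target] / mM |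
|---|---|---|---|---|---|---|---|
| 2.4 | 2.00 | 2.4 | 0.90 | 2.4 | 3.01 | 2.4 | 3.54 |
| 3.9 | 3.88 | 3.9 | 1.96 | 3.9 | 5.33 | 3.9 | 5.39 |
| 6.1 | 6.47 | 6.1 | 2.67 | 6.1 | 8.25 | 6.1 | 8.20 |
| 9.7 | 10.37 | 9.7 | 4.58 | 9.7 | 12.51 | 9.7 | 13.60 |
| 15 | 14.70 | 15 | 7.05 | 15 | 18.41 | 15 | 19.63 |
| 24 | 21.77 | 24 | 10.53 | 24 | 27.11 | 24 | 28.86 |
| 39 | 31.87 | 39 | 14.93 | 39 | 38.17 | 39 | 40.15 |
| 61 | 40.99 | 61 | 18.44 | 61 | 47.54 | 61 | 49.86 |

(readings scatter by 0.2 mM)

- Overall: starting material + partner -> target, with free catalyst as catalyst.
- Constant volume, constant temperature.
- Readings of a species count what is bound in complexes too.
- An order is taken over about fifteen percent of the charge, up and down.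

- apparent order in [partner] of the starting rate, round the charge of the ochre run (the rate where two percent of its starting material have turned into target)
- apparent order in [starting material] of the starting rate, round the charge of the ochre run (the rate where two percent of its starting material have turned into target) (one fixed amount of target, the same in the runs compared)
- the red run starts with 30.0 mM less of starting material and of partner than the ochre run, and with no target. Compared where both hold the same amount of starting material, once fifteen percent of what the red run was charged with has turned into target, is the red run faster, slower or alike (within a tenth)?
- target in the violet run at 61 min, as a share of the starting material charged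

If both charges rise by one factor at fixed free catalyst and the rate follows a power law, the rate rises by that factor to the power n, where n is the overall apparent order, the orders in starting material and partner added together. The amount to be made rises by the factor itself, so the time to a given share stretches by the factor to the power 1 − n.

The red flask gives a reading of n. Against ochre its starting material stands at 0.400 and its partner at 0.500, and the target ratio at 15 min stands in for the rate ratio:

s = mean charge factor = 0.447

n = ln(7.05 mM / 14.70 mM) / ln(s) = 0.913

This n, the power by which the rate follows the charge, is a reading. Because it lies below 1, this reckoning has the violet flask take longer than ochre to reach the same share: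

stretch = 4.00^(1 − n) = 1.13

violet at 61 min matches ochre at 54.1 min

A straight line between the ochre readings at 39 min and 61 min gives 38.1 mM there. This reckoning therefore puts violet at 76.2%, below ochre's share.

The amber flask, against ochre at 15 min, reads the partner's part of n:

order in partner = ln(18.41 mM / 14.70 mM) / ln(1.50) = 0.555

The forecast gives 0.65 in partner, 0.35 in starting material, slower for red and 79% for violet, higher than this reckoning. On the red comparison its words are: “This call is borderline”

    free catalyst + starting material → loaded catalyst + by-product (83.40 M⁻¹ min⁻¹)
    loaded catalyst + partner → target + free catalyst (21.30 M⁻¹ min⁻¹)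
    starting material + partner → target (0.1266 M⁻¹ min⁻¹)
    2 starting material ⇌ idle substrate dimer, settled at all times (52.80 M⁻¹)

The flask gives 0.59 in partner, 0.33 in starting material, alike for red where the forecast had slower, and 76.9% for violet, under ochre's share. Fitted with the main steps alone, the runs forecast 81.6% for violet. The green flask holds 3.00 times ochre's starting material at the same partner, and what remains of n after the partner's part is 0.358. That remainder gives a rate ratio of 1.48, and, set against the ochre rate at equal target, the rate ratio of the green flask stands at 1.4.

The earlier runs and the new flask are simulated with made-up constants, noise included.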